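Position labels used throughout: upper unit = ring A (C4a–C8a), pyran ring C (O1, C2, C3, C4), ring B on C2; lower catechin unit = ring D (C4a'–C8a'), pyran ring F (O1', C2', C3', C4'), ring E on C2'. "BrCat" stands for the 8-bromo-3,5,7,3',4'-penta-O-benzyl-(+)-catechin-6-yl group, i.e. (2R,3S)-3,5,7-tris(benzyloxy)-2-[3,4-bis(benzyloxy)phenyl]-8-bromochroman-6-yl.

## Analysis of the target

Compound 22 is a profisetinidin-type biflavanoid: a 5-deoxyflavan-3-ol (resorcinol-type ring A, pyran ring C, catechol ring B) is bonded through C4 to C6' of a (+)-catechin unit (phloroglucinol-type ring D, pyran ring F, catechol ring E). It has five stereocentres: C2' (R) and C3' (S) are those of natural catechin, and ring C carries C2 (S), C3 (R) and C4 (S). In ring C, ring B is trans to the C3 hydroxyl and the C3 hydroxyl is cis to ring D, so the aryl groups at C2 and C4 are trans to each other. The sensitive features are the seven phenolic hydroxyls (oxidised easily in base and air), the C4–C6' bond (a benzylic carbon para to the C7 oxygen joined to a very electron-rich arene, cleavable by strong acid) and the base-labile C2 and C2' centres once the para-hydroxyls of rings B and E are free. Three things make the synthesis hard: ring D has two nucleophilic positions, C6' and C8', and only C6' may be used; the 3,4-cis arrangement is the more crowded one; and the new centres lie beyond the twisted C4–C6' axis, so the catechin centres give almost no bias. The strategy rests on one feature: C4 is bonded to ring A and to ring D, and ring A carries O1 on C8a, ortho to C4a, so O1–C8a–C4a–C4 is the skeleton of an o-quinone methide with ring D on its exocyclic carbon. C2–C3 is then a two-carbon unit with an oxygen on each carbon if C2 is taken at the acetal level, so a phenol, an aldehyde and a cis-enediol ether can be united around C4 and ring B added afterwards at the acetal carbon.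

## Retrosynthetic reasoning

**22 from 21.** The last operation cuts the eight O–benzyl bonds and the C8'–Br bond by hydrogenolysis. Benzyl ethers are used on every phenol and on C3'–OH because they survive base, organozinc reagents, hydride and mild acid. The bromine on C8' blocks the more reactive ring D position so that C6' is formylated, lowers the basicity of ring D toward acid, and leaves without a step of its own.

**21 from 20, and 20 from 15 and 18.** The C2–ring B bond is cut. C2 is the only ring C carbon that leaves the key step at the acetal oxidation level, so it is the natural electrophile, and ring B is the nucleophile as arylzinc bromide 18. An ester on the C3 oxygen controls the step: it displaces the C2 leaving group to give the cis-fused dioxolenium ion 19, which can only be opened at C2 from the face opposite the C3 oxygen. That face is also opposite ring D, so 2,3-trans is expected. A pivalate is used rather than an acetate because the acyl carbon of an acetate-derived dioxolenium ion is open to the organozinc reagent, whereas the tert-butyl group shields it. Hydride then removes the pivalate to give 21.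

**15 from 14, 13 and 12.** These are functional group changes at C2 only: acetonide 12 is hydrolysed to lactol diol 13, both hydroxyls are pivaloylated (14), and the anomeric ester is exchanged for bromide (15). C3 and C4 are not touched, and the C2 configuration is irrelevant because every C2 epimer converges on 19.

**12 from 6, 7 and 8 (key disconnection).** Three bonds are cut: C4–C4a, C3–C4 and O1–C2. This reduces ring C to phenol 7 (ring A with O1), aldehyde 6 (C4 with ring D) and dioxole 8 (C2–C3 with both oxygens). No other cut gives three pieces of this simplicity, and no other cut makes the 3,4-cis relationship a direct result of a cycloaddition rule. Forward, a boron template first joins 7 and 6 ortho to the phenol oxygen (benzodioxaborin 9). Simply heating 9 would release the quinone methide with boron still on the phenol oxygen and with no handle for absolute control, so the boron is removed in the same flask by a diol to give o-hydroxybenzhydrol 10. A chiral Brønsted acid then generates E-quinone methide 11 and directs its endo [4+2] addition to the symmetrical 8. The step must deliver ortho regiochemistry on 7, the all-cis relative configuration, and the (3R,4S) absolute sense.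

**6 from 4, 3, 2 and 1.** The formyl carbon (future C4) is attached to C6' of the catechin unit. Catechin 1 supplies rings D, E and F with both stereocentres. Benzylation in two stages (phenols, then C3'–OH) gives 3, electrophilic bromination takes the more accessible C8' (4), and Vilsmeier–Haack formylation can then only occur at C6' (6).

**18 from 16.** Ring B comes from aryl bromide 16 by halogen–lithium exchange (17) and transmetalation with one equivalent of zinc bromide, so that each zinc carries one ring B aryl group.

## Alternatives that were turned down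

Alternative 1: ring D is dismantled last (C8'–C8a', C5'–C6', C7'–C8', C4a'–C5'). The precursors are diazo ketone A2, which carries ring F complete, and siloxyalkyne A3, the whole upper flavan with an alkynyl group on C4. Forward, irradiation triggers a Danheiser benzannulation (Wolff rearrangement, [2+2] addition to the alkyne, four-electron ring opening, six-electron ring closure) that grows ring D around C6' and gives A1.
- For: the 4→6 regiochemistry is built in, no blocking bromine is needed, and the two ring D oxygens come out differentiated. On this point it is stronger than the chosen route.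
- Against: all five stereocentres must be in place before the key step on fragments that cannot be drawn from catechin. A2 needs a de novo enantioselective synthesis of a 2-aryl-3-alkoxydihydropyran. A3 needs the complete 2,3-trans-3,4-cis ring C with an sp carbon at C4, so the stereochemical problem of ring C is only moved. The photochemical step must also work on a substrate full of absorbing arenes.
- Comparison: the step count would be roughly double. The chosen route pays for regiocontrol with one bromine atom and in return joins the halves in the step that also creates ring C and its two hardest centres.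

Alternative 2: O1–C2 and C2–C3 are cut, giving vinylphenol A5 (rings A and D on a 1,1-disubstituted alkene) and aldehyde A6. Forward, a chiral Brønsted acid condenses A6 with the phenol oxygen, the alkene attacks the activated carbon in a 6-endo mode, and proton loss gives flav-3-ene A4 with C2 set.
- For: ring B enters as a cheap aldehyde with no organometallic step, and the catalyst sits at the carbon that becomes C2. For the skeleton step count and for the proximity of catalyst to the new centre it is equal or better.
- Against: only one of three centres is set. C3 and C4 must then come from the trisubstituted C3=C4 bond of A4 by a net anti addition of H and OH (hydroxyl cis to ring D). Hydroboration adds syn and would give the 3,4-trans isomer. Epoxidation followed by hydride opening with inversion would have to occur at a tertiary, doubly benzylic C4 that prefers to ionise and rearrange. A4 can also lose its C2 configuration by reversible electrocyclic opening of the pyran ring, and the alkene of A5 is a poor nucleophile because ring D is twisted out of conjugation.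
- Comparison: the chosen route obtains the C3/C4 cis relationship from the endo rule in one step and leaves only C2, which a neighbouring group controls.

Alternative 3: O1–C2 and the C3–O bond are cut, giving (E)-alkene A8 with C4 already configured and the ring A phenol silylated. Forward, Shi epoxidation of C2=C3 and desilylation let the phenoxide open the oxirane at benzylic C2 in a 6-endo mode with inversion, giving A7, which is identical with 21.
- For: face selection on a trans-disubstituted alkene is reagent-controlled and predictable, 2,3-trans results directly, and the product is one step from the target. Its end game is shorter and its absolute control at C2 and C3 better founded than in the chosen route.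
- Against: the C4 centre of A8, carrying two different electron-rich aryl groups and a vinyl group, must first be made enantiopure, and any arylation with ring D as nucleophile meets the C6'/C8' problem again. The C3/C4 relationship then depends on the reagent overriding the allylic centre. The oxirane carbon C2 bears a dialkoxyphenyl group, so opening drifts toward an SN1 course with loss of the 2,3 relationship, and 5-exo attack at C3 competes.
- Comparison: the chosen route solves the C4 problem (bond C4–C4a and C3 relative to C4) in the convergent step itself and needs far fewer steps to reach the same compound 21.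

Key step: step 5

Assumption: 2,2-dimethyl-1,3-dioxole (8) is taken as a purchasable, volatile and acid-sensitive reagent and is used in excess.

## Route

Step 1
Reactants: 1 (+)-catechin
Product: 2 5,7,3',4'-tetra-O-benzyl-(+)-catechin
Conditions: BnBr (4.4 equiv.), K2CO3, DMF, 0 °C → rt, argon
Reagents that add atoms: benzyl bromide, BrCc1ccccc1
Why: Williamson etherification; carbonate deprotonates only the four phenols, and mild base with exclusion of air avoids C2 epimerisation, so C3–OH stays free.

Step 2
Reactants: 2 5,7,3',4'-tetra-O-benzyl-(+)-catechin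
Product: 3 3,5,7,3',4'-penta-O-benzyl-(+)-catechin
Conditions: NaH, BnBr, Bu4NI (cat.), THF/DMF, 0 °C → rt
Reagents that add atoms: benzyl bromide, BrCc1ccccc1
Why: Williamson etherification of the secondary alkoxide; with all phenols capped the strong base cannot open ring F, so C2 and C3 are safe.

Step 3
Reactants: 3 3,5,7,3',4'-penta-O-benzyl-(+)-catechin
Product: 4 8-bromo-3,5,7,3',4'-penta-O-benzyl-(+)-catechin
Conditions: N-bromosuccinimide (1.0 equiv.), CH2Cl2, −40 °C → 0 °C
Reagents that add atoms: N-bromosuccinimide, O=C1CCC(=O)N1Br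
Why: Electrophilic aromatic bromination; C8 lies between the small ring oxygen and one benzyloxy group and is more accessible than C6, which is flanked by two benzyloxy groups, so monobromination should take C8.

Step 4
Reactants: 4 8-bromo-3,5,7,3',4'-penta-O-benzyl-(+)-catechin
Product: 6 8-bromo-6-formyl-3,5,7,3',4'-penta-O-benzyl-(+)-catechin, via iminium chloride 5 (not isolated)
Conditions: POCl3, DMF, 0 °C → 70 °C; then aq. NaOAc, rt
Reagents that add atoms: N,N-dimethylformamide, CN(C)C=O; water, O
Why: Vilsmeier–Haack formylation; C6 is the only free position of ring D and is activated by two ortho oxygens and the para ring oxygen, as in the formylation of phloroglucinol triethers; benzyl ethers tolerate the conditions and the iminium salt is hydrolysed on work-up.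

Step 5
Reactants: 6 8-bromo-6-formyl-3,5,7,3',4'-penta-O-benzyl-(+)-catechin; 7 3-benzyloxyphenol; 8 2,2-dimethyl-1,3-dioxole
Product: 12 (2R,3R,4S)-7-benzyloxy-4-BrCat-2,3-O-isopropylidenechroman-2,3-diol (all-cis), via benzodioxaborin 9 (not isolated), via o-hydroxybenzhydrol 10 (not isolated), via o-quinone methide 11 (not isolated)
Conditions: (i) PhB(OH)2 (1.1 equiv.), EtCO2H (cat.), 4 Å MS, toluene, 80 °C; (ii) pinacol (1.05 equiv.), rt, then evaporation of EtCO2H; (iii) 8 (5 equiv.), 3,3'-bis(2,4,6-triisopropylphenyl)-1,1'-binaphthyl-2,2'-diyl hydrogen phosphate (10 mol%, whichever antipode gives 12), 4 Å MS, toluene, −20 °C → rt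
Reagents that add atoms: none
Why: Three known reaction types are run in one flask: boron-templated ortho-hydroxyalkylation of a phenol by an aldehyde, acid-induced dehydration of an o-hydroxybenzhydrol to an o-quinone methide, and its inverse-electron-demand hetero-Diels–Alder reaction with an enol ether under a chiral phosphoric acid. Phenol 7 and PhB(OH)2 form an aryl boronate that binds the formyl oxygen of 6 and delivers its carbon through a six-membered transition state to the ortho carbon para to the benzyloxy group (the position between the two oxygens is more hindered), which fixes C4–C4a and gives 9; pinacol then removes the boron so that the phenol oxygen of 10 is free for hydrogen bonding to the catalyst. The chiral acid ionises the doubly activated benzhydrol (para-benzyloxy ring A, trialkoxy ring D) to the E-quinone methide 11, with ring D turned away from the carbonyl group. Ring C is closed by an intermolecular [4+2] cycloaddition of the heterodiene O=C8a–C4a=C4 onto the C=C bond of 8, forming C3–C4 and O1–C2, and because 8 is symmetrical there is no regiochemical question. C3 and C4 are controlled by the endo transition state, which puts the dioxole oxygens under the heterodiene and so the C3 oxygen cis to the outward ring D; C2 is controlled by suprafacial addition to the five-membered cis-enediol ether, which makes the C2 and C3 oxygens cis, so the adduct should be all-cis. The catechin centres are too remote from C4 to distinguish the two faces, so the phosphate, hydrogen-bonded to the quinone methide oxygen, has to shield one of them; the catalyst enantiomer that delivers the drawn configuration is chosen by trial. Chemoselectivity depends on the excess of 8 and on no free 7 being left when the quinone methide is released.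

Step 6
Reactants: 12 (2R,3R,4S)-7-benzyloxy-4-BrCat-2,3-O-isopropylidenechroman-2,3-diol
Product: 13 (3R,4S)-7-benzyloxy-4-BrCat-chroman-2,3-diol (lactol, C2 anomers)
Conditions: AcOH/H2O (4:1), THF, 50 °C
Reagents that add atoms: none
Why: Acid hydrolysis of the isopropylidene acetal through the 2-alkoxyprop-2-yl cation; the C2–O and C3–O bonds are not broken, so C3 and C4 are untouched, and the weak acid should spare the benzyl ethers and the C4–C6' bond.

Step 7
Reactants: 13 (3R,4S)-7-benzyloxy-4-BrCat-chroman-2,3-diol
Product: 14 (3R,4S)-7-benzyloxy-4-BrCat-chroman-2,3-diyl bis(2,2-dimethylpropanoate) (C2 anomers)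
Conditions: PivCl, DMAP, pyridine, CH2Cl2, 0 °C → 40 °C
Reagents that add atoms: pivaloyl chloride, CC(C)(C)C(=O)Cl
Why: Nucleophile-catalysed acylation of the lactol hydroxyl and the C3 hydroxyl, as in the peracylation of sugar lactols; the six-membered hemiacetal form dominates, so the ring stays closed.

Step 8
Reactants: 14 (3R,4S)-7-benzyloxy-4-BrCat-chroman-2,3-diyl bis(2,2-dimethylpropanoate)
Product: 15 (3R,4S)-7-benzyloxy-2-bromo-4-BrCat-chroman-3-yl 2,2-dimethylpropanoate (C2 anomers, used crude)
Conditions: Me3SiBr, BiBr3 (cat.), CH2Cl2, 0 °C → rt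
Reagents that add atoms: bromotrimethylsilane, C[Si](C)(C)Br
Why: Exchange of an anomeric ester for bromide as in glycosyl bromide synthesis; only the acetal-type ester at C2 ionises, assisted by the C3 pivalate, and the conditions are milder than HBr in acetic acid toward benzyl ethers and the C4–C6' bond.

Step 9
Reactants: 16 4-bromo-1,2-bis(benzyloxy)benzene
Product: 18 [3,4-bis(benzyloxy)phenyl]zinc bromide (solution containing LiBr), via aryllithium 17 (not isolated)
Conditions: n-BuLi (1.0 equiv.), toluene/n-Bu2O, −10 °C; then ZnBr2·LiBr (1.0 equiv.) in n-Bu2O, 0 °C → rt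
Reagents that add atoms: zinc bromide, Br[Zn]Br
Why: Bromine–lithium exchange followed by transmetalation with one equivalent of ZnBr2 gives the arylzinc bromide; the weakly coordinating solvent mixture keeps the zinc centre Lewis acidic for step 10.

Step 10
Reactants: 15 (3R,4S)-7-benzyloxy-2-bromo-4-BrCat-chroman-3-yl 2,2-dimethylpropanoate; 18 [3,4-bis(benzyloxy)phenyl]zinc bromide
Product: 20 (2S,3R,4S)-7-benzyloxy-2-[3,4-bis(benzyloxy)phenyl]-4-BrCat-chroman-3-yl 2,2-dimethylpropanoate, via dioxolenium bromide 19 (not isolated)
Conditions: 18 (1.5 equiv.), toluene/n-Bu2O, 90 °C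
Reagents that add atoms: none
Why: Uncatalysed arylzinc substitution of an α-bromo ether with anchimeric assistance, the reaction type used for 1,2-trans C-aryl glycosides from pivaloylated glycosyl bromides; zinc takes up bromide, the C3 pivalate closes to the cis-fused dioxolenium ion 19 on the face of the C3 oxygen, and the aryl group is delivered to C2 from the opposite face, which is also the face away from ring D, setting C2 trans to the C3 oxygen. The tert-butyl group blocks attack at the acyl carbon, and the aryl bromide on ring D is inert without a transition-metal catalyst.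

Step 11
Reactants: 20 (2S,3R,4S)-7-benzyloxy-2-[3,4-bis(benzyloxy)phenyl]-4-BrCat-chroman-3-yl 2,2-dimethylpropanoate
Product: 21 (2S,3R,4S)-7-benzyloxy-2-[3,4-bis(benzyloxy)phenyl]-4-BrCat-chroman-3-ol
Conditions: i-Bu2AlH, CH2Cl2, −78 °C → 0 °C; aq. potassium sodium tartrate
Reagents that add atoms: none
Why: Reductive cleavage of a hindered ester by an aluminium hydride; no stereocentre is epimerisable under these conditions, and benzyl ethers and the aryl bromide are inert.

Step 12
Reactants: 21 (2S,3R,4S)-7-benzyloxy-2-[3,4-bis(benzyloxy)phenyl]-4-BrCat-chroman-3-ol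
Product: 22 (2S,3R,4S)-2-(3,4-dihydroxyphenyl)-4-[(2R,3S)-2-(3,4-dihydroxyphenyl)-3,5,7-trihydroxychroman-6-yl]chromane-3,7-diol
Conditions: H2 (1 atm), Pd(OH)2 on carbon, NaOAc, THF/MeOH/H2O, rt
Reagents that add atoms: none
Why: Catalytic hydrogenolysis of the eight benzyl ethers together with hydrodebromination at C8'; acetate buffers the HBr formed so that the acid-labile C4–C6' bond and the C2 centres are not endangered, and the neutral reducing medium protects the free polyphenol from oxidation.

## Compound list

1 | (+)-catechin, (2R,3S)-2-(3,4-dihydroxyphenyl)chromane-3,5,7-triol | O[C@H]1Cc2c(O)cc(O)cc2O[C@@H]1c1ccc(O)c(O)c1 | starting material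
2 | 5,7,3',4'-tetra-O-benzyl-(+)-catechin | O[C@H]1Cc2c(OCc3ccccc3)cc(OCc3ccccc3)cc2O[C@@H]1c1ccc(OCc2ccccc2)c(OCc2ccccc2)c1 | intermediate
3 | 3,5,7,3',4'-penta-O-benzyl-(+)-catechin | c1ccccc1CO[C@H]1Cc2c(OCc3ccccc3)cc(OCc3ccccc3)cc2O[C@@H]1c1ccc(OCc2ccccc2)c(OCc2ccccc2)c1 | intermediate
4 | 8-bromo-3,5,7,3',4'-penta-O-benzyl-(+)-catechin | c1ccccc1CO[C@H]1Cc2c(OCc3ccccc3)cc(OCc3ccccc3)c(Br)c2O[C@@H]1c1ccc(OCc2ccccc2)c(OCc2ccccc2)c1 | intermediate
5 | N,N-dimethyl-(BrCat-methylidene)iminium chloride | C[N+](C)=Cc1c(OCc3ccccc3)c(Br)c2c(c1OCc1ccccc1)C[C@H](OCc1ccccc1)[C@@H](c1ccc(OCc3ccccc3)c(OCc3ccccc3)c1)O2.[Cl-] | intermediate (not isolated)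
6 | 8-bromo-6-formyl-3,5,7,3',4'-penta-O-benzyl-(+)-catechin | O=Cc1c(OCc3ccccc3)c(Br)c2c(c1OCc1ccccc1)C[C@H](OCc1ccccc1)[C@@H](c1ccc(OCc3ccccc3)c(OCc3ccccc3)c1)O2 | intermediate
7 | 3-benzyloxyphenol | Oc1cccc(OCc2ccccc2)c1 | starting material
8 | 2,2-dimethyl-1,3-dioxole | CC1(C)OC=CO1 | starting material
9 | 7-benzyloxy-2-phenyl-4-BrCat-4H-1,3,2-benzodioxaborin (both C4 epimers) | c1ccccc1COc1ccc2c(c1)OB(c1ccccc1)OC2c1c(OCc3ccccc3)c(Br)c2c(c1OCc1ccccc1)C[C@H](OCc1ccccc1)[C@@H](c1ccc(OCc3ccccc3)c(OCc3ccccc3)c1)O2 | intermediate (not isolated)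
10 | 5-benzyloxy-2-[hydroxy(BrCat)methyl]phenol (both carbinol epimers) | Oc1cc(OCc2ccccc2)ccc1C(O)c1c(OCc3ccccc3)c(Br)c2c(c1OCc1ccccc1)C[C@H](OCc1ccccc1)[C@@H](c1ccc(OCc3ccccc3)c(OCc3ccccc3)c1)O2 | intermediate (not isolated)
11 | (E)-3-benzyloxy-6-(BrCat-methylidene)cyclohexa-2,4-dien-1-one | O=C1C=C(OCc2ccccc2)C=C/C1=C\c1c(OCc3ccccc3)c(Br)c2c(c1OCc1ccccc1)C[C@H](OCc1ccccc1)[C@@H](c1ccc(OCc3ccccc3)c(OCc3ccccc3)c1)O2 | intermediate (not isolated)
12 | (2R,3R,4S)-7-benzyloxy-4-BrCat-2,3-O-isopropylidenechroman-2,3-diol (all-cis) | c1ccccc1COc1ccc2c(c1)O[C@@H]3OC(C)(C)O[C@@H]3[C@@H]2c1c(OCc3ccccc3)c(Br)c2c(c1OCc1ccccc1)C[C@H](OCc1ccccc1)[C@@H](c1ccc(OCc3ccccc3)c(OCc3ccccc3)c1)O2 | intermediate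
13 | (3R,4S)-7-benzyloxy-4-BrCat-chroman-2,3-diol (lactol, C2 anomers) | c1ccccc1COc1ccc2c(c1)OC(O)[C@H](O)[C@@H]2c1c(OCc3ccccc3)c(Br)c2c(c1OCc1ccccc1)C[C@H](OCc1ccccc1)[C@@H](c1ccc(OCc3ccccc3)c(OCc3ccccc3)c1)O2 | intermediate
14 | (3R,4S)-7-benzyloxy-4-BrCat-chroman-2,3-diyl bis(2,2-dimethylpropanoate) (C2 anomers) | c1ccccc1COc1ccc2c(c1)OC(OC(=O)C(C)(C)C)[C@H](OC(=O)C(C)(C)C)[C@@H]2c1c(OCc3ccccc3)c(Br)c2c(c1OCc1ccccc1)C[C@H](OCc1ccccc1)[C@@H](c1ccc(OCc3ccccc3)c(OCc3ccccc3)c1)O2 | intermediate
15 | (3R,4S)-7-benzyloxy-2-bromo-4-BrCat-chroman-3-yl 2,2-dimethylpropanoate (C2 anomers) | c1ccccc1COc1ccc2c(c1)OC(Br)[C@H](OC(=O)C(C)(C)C)[C@@H]2c1c(OCc3ccccc3)c(Br)c2c(c1OCc1ccccc1)C[C@H](OCc1ccccc1)[C@@H](c1ccc(OCc3ccccc3)c(OCc3ccccc3)c1)O2 | intermediate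
16 | 4-bromo-1,2-bis(benzyloxy)benzene | Brc1ccc(OCc2ccccc2)c(OCc2ccccc2)c1 | starting material
17 | 3,4-bis(benzyloxy)phenyllithium | [Li]c1ccc(OCc2ccccc2)c(OCc2ccccc2)c1 | intermediate (not isolated)
18 | [3,4-bis(benzyloxy)phenyl]zinc bromide | Br[Zn]c1ccc(OCc2ccccc2)c(OCc2ccccc2)c1 | intermediate
19 | 2-tert-butyl-1,3-dioxolan-2-ylium bromide cis-fused across C2–C3 of 7-benzyloxy-4-BrCat-chroman, both ring oxygens on the face of ring D | c1ccccc1COc1ccc2c(c1)O[C@@H]3O[C+](C(C)(C)C)O[C@@H]3[C@@H]2c1c(OCc3ccccc3)c(Br)c2c(c1OCc1ccccc1)C[C@H](OCc1ccccc1)[C@@H](c1ccc(OCc3ccccc3)c(OCc3ccccc3)c1)O2.[Br-] | intermediate (not isolated)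
20 | (2S,3R,4S)-7-benzyloxy-2-[3,4-bis(benzyloxy)phenyl]-4-BrCat-chroman-3-yl 2,2-dimethylpropanoate | c1ccccc1COc1ccc2c(c1)O[C@@H](c1ccc(OCc3ccccc3)c(OCc3ccccc3)c1)[C@H](OC(=O)C(C)(C)C)[C@@H]2c1c(OCc3ccccc3)c(Br)c2c(c1OCc1ccccc1)C[C@H](OCc1ccccc1)[C@@H](c1ccc(OCc3ccccc3)c(OCc3ccccc3)c1)O2 | intermediate
21 | (2S,3R,4S)-7-benzyloxy-2-[3,4-bis(benzyloxy)phenyl]-4-BrCat-chroman-3-ol | c1ccccc1COc1ccc2c(c1)O[C@@H](c1ccc(OCc3ccccc3)c(OCc3ccccc3)c1)[C@H](O)[C@@H]2c1c(OCc3ccccc3)c(Br)c2c(c1OCc1ccccc1)C[C@H](OCc1ccccc1)[C@@H](c1ccc(OCc3ccccc3)c(OCc3ccccc3)c1)O2 | intermediate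
22 | (2S,3R,4S)-2-(3,4-dihydroxyphenyl)-4-[(2R,3S)-2-(3,4-dihydroxyphenyl)-3,5,7-trihydroxychroman-6-yl]chromane-3,7-diol | Oc1ccc2c(c1)O[C@@H](c1ccc(O)c(O)c1)[C@H](O)[C@@H]2c1c(O)cc2c(c1O)C[C@H](O)[C@@H](c1ccc(O)c(O)c1)O2 | target

## Step count and least certain steps

Total: 12 steps. Longest linear sequence: 11 steps (steps 1–8 and 10–12 from catechin 1); step 9 is a one-step side branch.

**Step 5 (key step).** The most likely failure is poor facial selectivity. Ring D is twisted out of the quinone methide plane, its two ortho benzyloxy groups look alike from either face, and the dioxole has no hydrogen-bond donor for the catalyst, so both all-cis adducts may form. A second risk is capture of the quinone methide by unreacted phenol 7 or slow ortho-alkylation by the hindered aldehyde. Fallback: setting out from 6, 7 and 8, the same assembly is run without the chiral acid (diphenyl hydrogen phosphate, or heating at 80 °C), accepting both all-cis isomers. The unwanted all-cis facial isomer, (2S,3S,4R)-7-benzyloxy-4-BrCat-2,3-O-isopropylidenechroman-2,3-diol F1, is a diastereomer of 12 and is removed by chromatography or crystallisation. The route is rejoined at 12, with control by separation in place of control by catalyst.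

**Step 10.** The most likely failure is slow ionisation at C2, whose oxygen is an aryl ether oxygen and a weaker donor than in a sugar, combined with slow aryl transfer from the arylzinc halide, which is only a moderate nucleophile. This would allow elimination of HBr across C2–C3, or loss of face control if the pivalate does not participate. Fallback, setting out from lactol 13 and bromide 16: 16 is converted with magnesium into 3,4-bis(benzyloxy)phenylmagnesium bromide F2, which in excess adds to the open hydroxy-aldehyde form of 13 under chelation by the C3 alkoxide. This gives 1-[3,4-bis(benzyloxy)phenyl]-3-(4-benzyloxy-2-hydroxyphenyl)-3-BrCat-propane-1,2-diol F3. Triethyl orthoformate with pyridinium p-toluenesulfonate then closes ring C at the cation-like benzylic carbon, giving the 2,3-trans 3-O-formate, (2S,3R,4S)-7-benzyloxy-2-[3,4-bis(benzyloxy)phenyl]-4-BrCat-chroman-3-yl formate F4. Methanolysis with K2CO3 returns to the route at 21. This replaces steps 7, 8, 10 and 11, with C2 set by ring closure instead of by neighbouring-group participation.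

**Step 4.** The most likely failure is sluggish attack of the bulky chloroiminium electrophile at C6, which lies between two benzyloxy groups on a ring deactivated by bromine. The heating then required could cause partial debenzylation by HCl. Fallback, setting out from 4: iodination at C6 (N-iodosuccinimide, catalytic CF3CO2H, CH2Cl2) gives 8-bromo-6-iodo-3,5,7,3',4'-penta-O-benzyl-(+)-catechin F5. Selective iodine–magnesium exchange with i-PrMgCl·LiCl at −30 °C, where the bromide exchanges far more slowly, gives the 6-magnesio-8-bromo-penta-O-benzylcatechin chloride F6. Quenching with DMF comes back at 6.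

**Step 12.** The most likely failure is incomplete hydrogenolysis. Bromide released at the catalyst slows cleavage of the hindered benzyl ethers, and any unbuffered HBr threatens the C4–C6' bond. Fallback, setting out from 21: the bromine is first removed by radical chain reduction (Bu3SnH, azobisisobutyronitrile, toluene, 90 °C) to give the bromine-free octa-O-benzyl ether, (2S,3R,4S)-7-benzyloxy-2-[3,4-bis(benzyloxy)phenyl]-4-[3,5,7,3',4'-penta-O-benzyl-(+)-catechin-6-yl]chroman-3-ol F7. F7 is then hydrogenolysed over Pd(OH)2 on carbon under neutral conditions, arriving at 22.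

## Further compounds

F1 | step 5 | (2S,3S,4R)-7-benzyloxy-4-BrCat-2,3-O-isopropylidenechroman-2,3-diol (all-cis facial isomer of 12) | c1ccccc1COc1ccc2c(c1)O[C@H]3OC(C)(C)O[C@H]3[C@H]2c1c(OCc3ccccc3)c(Br)c2c(c1OCc1ccccc1)C[C@H](OCc1ccccc1)[C@@H](c1ccc(OCc3ccccc3)c(OCc3ccccc3)c1)O2
F2 | step 10 | 3,4-bis(benzyloxy)phenylmagnesium bromide | Br[Mg]c1ccc(OCc2ccccc2)c(OCc2ccccc2)c1
F3 | step 10 | 1-[3,4-bis(benzyloxy)phenyl]-3-(4-benzyloxy-2-hydroxyphenyl)-3-BrCat-propane-1,2-diol (C2 and C3 of the chain as C3 and C4 of 13; carbinol C1 epimers) | OC(c1ccc(OCc3ccccc3)c(OCc3ccccc3)c1)[C@H](O)[C@@H](c1ccc(OCc3ccccc3)cc1O)c1c(OCc3ccccc3)c(Br)c2c(c1OCc1ccccc1)C[C@H](OCc1ccccc1)[C@@H](c1ccc(OCc3ccccc3)c(OCc3ccccc3)c1)O2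
F4 | step 10 | (2S,3R,4S)-7-benzyloxy-2-[3,4-bis(benzyloxy)phenyl]-4-BrCat-chroman-3-yl formate | c1ccccc1COc1ccc2c(c1)O[C@@H](c1ccc(OCc3ccccc3)c(OCc3ccccc3)c1)[C@H](OC=O)[C@@H]2c1c(OCc3ccccc3)c(Br)c2c(c1OCc1ccccc1)C[C@H](OCc1ccccc1)[C@@H](c1ccc(OCc3ccccc3)c(OCc3ccccc3)c1)O2
F5 | step 4 | 8-bromo-6-iodo-3,5,7,3',4'-penta-O-benzyl-(+)-catechin | c1ccccc1CO[C@H]1Cc2c(OCc3ccccc3)c(I)c(OCc3ccccc3)c(Br)c2O[C@@H]1c1ccc(OCc2ccccc2)c(OCc2ccccc2)c1
F6 | step 4 | [8-bromo-3,5,7,3',4'-penta-O-benzyl-(+)-catechin-6-yl]magnesium chloride | c1ccccc1CO[C@H]1Cc2c(OCc3ccccc3)c([Mg]Cl)c(OCc3ccccc3)c(Br)c2O[C@@H]1c1ccc(OCc2ccccc2)c(OCc2ccccc2)c1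
F7 | step 12 | (2S,3R,4S)-7-benzyloxy-2-[3,4-bis(benzyloxy)phenyl]-4-[3,5,7,3',4'-penta-O-benzyl-(+)-catechin-6-yl]chroman-3-ol (bromine-free) | c1ccccc1COc1ccc2c(c1)O[C@@H](c1ccc(OCc3ccccc3)c(OCc3ccccc3)c1)[C@H](O)[C@@H]2c1c(OCc3ccccc3)cc2c(c1OCc1ccccc1)C[C@H](OCc1ccccc1)[C@@H](c1ccc(OCc3ccccc3)c(OCc3ccccc3)c1)O2
A1 | alternative 1 | benzyl-protected 22 with free C5' phenol and C7' triisopropylsilyl ether | c1ccccc1COc1ccc2c(c1)O[C@@H](c1ccc(OCc3ccccc3)c(OCc3ccccc3)c1)[C@H](OCc1ccccc1)[C@@H]2c1c(O[Si](C(C)C)(C(C)C)C(C)C)cc2c(c1O)C[C@H](OCc1ccccc1)[C@@H](c1ccc(OCc3ccccc3)c(OCc3ccccc3)c1)O2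
A2 | alternative 1 | (2R,3S)-3-benzyloxy-2-[3,4-bis(benzyloxy)phenyl]-6-(diazoacetyl)-3,4-dihydro-2H-pyran | [N-]=[N+]=CC(=O)C1=CC[C@H](OCc2ccccc2)[C@@H](c2ccc(OCc3ccccc3)c(OCc3ccccc3)c2)O1
A3 | alternative 1 | (2S,3R)-3,7-bis(benzyloxy)-2-[3,4-bis(benzyloxy)phenyl]-4-[(triisopropylsilyloxy)ethynyl]chroman, C4 configured as in 22 | c1ccccc1COc1ccc2c(c1)O[C@@H](c1ccc(OCc3ccccc3)c(OCc3ccccc3)c1)[C@H](OCc1ccccc1)[C@@H]2C#CO[Si](C(C)C)(C(C)C)C(C)C
A4 | alternative 2 | (2R)-7-benzyloxy-2-[3,4-bis(benzyloxy)phenyl]-4-BrCat-2H-chromene | c1ccccc1COc1ccc2c(c1)O[C@@H](c1ccc(OCc3ccccc3)c(OCc3ccccc3)c1)C=C2c1c(OCc3ccccc3)c(Br)c2c(c1OCc1ccccc1)C[C@H](OCc1ccccc1)[C@@H](c1ccc(OCc3ccccc3)c(OCc3ccccc3)c1)O2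
A5 | alternative 2 | 5-benzyloxy-2-[1-(BrCat)ethenyl]phenol | Oc1cc(OCc2ccccc2)ccc1C(=C)c1c(OCc3ccccc3)c(Br)c2c(c1OCc1ccccc1)C[C@H](OCc1ccccc1)[C@@H](c1ccc(OCc3ccccc3)c(OCc3ccccc3)c1)O2
A6 | alternative 2 | 3,4-bis(benzyloxy)benzaldehyde | O=Cc1ccc(OCc2ccccc2)c(OCc2ccccc2)c1
A7 | alternative 3 | (2S,3R,4S)-7-benzyloxy-2-[3,4-bis(benzyloxy)phenyl]-4-BrCat-chroman-3-ol (identical with 21) | c1ccccc1COc1ccc2c(c1)O[C@@H](c1ccc(OCc3ccccc3)c(OCc3ccccc3)c1)[C@H](O)[C@@H]2c1c(OCc3ccccc3)c(Br)c2c(c1OCc1ccccc1)C[C@H](OCc1ccccc1)[C@@H](c1ccc(OCc3ccccc3)c(OCc3ccccc3)c1)O2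
A8 | alternative 3 | tert-butyldimethylsilyl ether of 5-benzyloxy-2-[(E)-3-[3,4-bis(benzyloxy)phenyl]-1-(BrCat)prop-2-en-1-yl]phenol, C4 configured as in 22 | CC(C)(C)[Si](C)(C)Oc1cc(OCc2ccccc2)ccc1[C@H](/C=C/c1ccc(OCc2ccccc2)c(OCc2ccccc2)c1)c1c(OCc3ccccc3)c(Br)c2c(c1OCc1ccccc1)C[C@H](OCc1ccccc1)[C@@H](c1ccc(OCc3ccccc3)c(OCc3ccccc3)c1)O2
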